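**Plan**

- Retrosynthesis: the three O–benzyl bonds go last, then the lactone C1–O2 bond of the isocoumarin (keto acid to enol lactone). Ring B is then cut through C6–C7, C8–C8a and C5–C6 into a ring A aryl ethynyl ether and a 2-substituted vinylketene, which comes from an α-diazo enone.
- Enabling feature: ring B is a 1,3-dioxygenated benzene (C6–OMe, C8–OAr) whose neighbouring carbons C8a and C4a both carry carbon. A vinylketene and a heteroatom-substituted alkyne give exactly this pattern.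
- Forward, ring A: orsellinic acid supplies ring A; it gains a ring oxygen next to its methyl group (bromide, boronate, phenol) and the oxoheptyl chain (lateral acylation). The phenol then becomes the ethynyl ether via trichloroethylene.
- Forward, ring B: the diazo enone is joined from hexanal, 2,3-dibromopropene and a silyloxypropanal. The benzannulation builds ring B directly on the ether oxygen; the pyranone ring closes afterwards and hydrogenolysis finishes.
- Stereochemistry: the target has no stereocentre. The racemic carbinols, the cyclobutenone carbon and the dichlorovinyl geometry met on the way are all erased.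

Key step: step 14

Assumption: orsellinic acid, N-methoxy-N-methylhexanamide and 3-[(tert-butyldimethylsilyl)oxy]propanal are taken as purchasable; ring B positions are given in isocoumarin numbering.

**Route**

Step 1
Reactants: 1 orsellinic acid (2,4-dihydroxy-6-methylbenzoic acid)
Product: 2 benzyl 2,4-bis(benzyloxy)-6-methylbenzoate
Conditions: BnBr (3.5 equiv), K2CO3, DMF, rt → 60 °C
Reagents that add atoms: benzyl bromide, BrCc1ccccc1
Why: Williamson O-alkylation of the carboxylate and both phenoxides in one operation installs three groups that all leave together by hydrogenolysis at the end.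

Step 2
Reactants: 2 benzyl 2,4-bis(benzyloxy)-6-methylbenzoate
Product: 3 benzyl 4,6-bis(benzyloxy)-3-bromo-2-methylbenzoate
Conditions: NBS (1.0 equiv), MeCN, 0 °C → rt, dark
Reagents that add atoms: N-bromosuccinimide, O=C1CCC(=O)N1Br
Why: Electrophilic aromatic bromination should go to the ring carbon next to the methyl group (para to one benzyloxy group, ortho to the other), the position between the two ethers being more crowded, as halogenation of orsellinates does.

Step 3
Reactants: 3 benzyl 4,6-bis(benzyloxy)-3-bromo-2-methylbenzoate; 4 N-methoxy-N-methylhexanamide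
Product: 6 benzyl 4,6-bis(benzyloxy)-3-bromo-2-(2-oxoheptyl)benzoate, via lithiated toluate 5 (not isolated)
Conditions: LiN(i-Pr)2 (1.2 equiv), THF, −78 °C; then 4, −78 °C; aq. NH4Cl
Reagents that add atoms: none
Why: Lateral (toluate) lithiation of the ortho-methyl group followed by Weinreb ketone synthesis, in which the chelated tetrahedral adduct should hold back both over-addition and lactonisation until the quench.

Step 4
Reactants: 6 benzyl 4,6-bis(benzyloxy)-3-bromo-2-(2-oxoheptyl)benzoate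
Product: 7 benzyl 4,6-bis(benzyloxy)-3-bromo-2-[(2-pentyl-1,3-dioxolan-2-yl)methyl]benzoate
Conditions: Me3SiOCH2CH2OSiMe3, Me3SiOTf (cat.), CH2Cl2, −78 → −20 °C; pyridine quench
Reagents that add atoms: 1,2-bis(trimethylsilyloxy)ethane, C[Si](C)(C)OCCO[Si](C)(C)C
Why: Noyori ketalisation runs aprotic and cold, conditions under which the keto ester should not close to an isocoumarin.

Step 5
Reactants: 7 benzyl 4,6-bis(benzyloxy)-3-bromo-2-[(2-pentyl-1,3-dioxolan-2-yl)methyl]benzoate
Product: 9 benzyl 4,6-bis(benzyloxy)-3-hydroxy-2-[(2-pentyl-1,3-dioxolan-2-yl)methyl]benzoate, via pinacol boronate 8 (not isolated)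
Conditions: B2pin2, Pd(OAc)2 (cat.), SPhos, KOAc, 1,4-dioxane, 90 °C; then 30% H2O2, aq. NaOH, THF, 0 °C
Reagents that add atoms: hydrogen peroxide, OO (phenol oxygen); bis(pinacolato)diboron, CC1(C)OB(OC1(C)C)B1OC(C)(C)C(C)(C)O1 (boron of 8 only)
Why: Miyaura borylation with a bulky biaryl phosphine should accept the doubly ortho-substituted bromide, and oxidative aryl migration from boron to oxygen then gives the phenol without touching the hindered ester.

Step 6
Reactants: 9 benzyl 4,6-bis(benzyloxy)-3-hydroxy-2-[(2-pentyl-1,3-dioxolan-2-yl)methyl]benzoate; 10 trichloroethylene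
Product: 12 benzyl 4,6-bis(benzyloxy)-3-{[(E)-1,2-dichloroethenyl]oxy}-2-[(2-pentyl-1,3-dioxolan-2-yl)methyl]benzoate, via dichloroacetylene 11 (not isolated)
Conditions: K2CO3, DMF, 70 °C
Reagents that add atoms: none
Why: Base-induced elimination–addition: trichloroethylene loses HCl to dichloroacetylene, to which the phenoxide should add in anti fashion to give the E dichlorovinyl ether.

Step 7
Reactants: 12 benzyl 4,6-bis(benzyloxy)-3-{[(E)-1,2-dichloroethenyl]oxy}-2-[(2-pentyl-1,3-dioxolan-2-yl)methyl]benzoate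
Product: 15 benzyl 4,6-bis(benzyloxy)-3-(ethynyloxy)-2-[(2-pentyl-1,3-dioxolan-2-yl)methyl]benzoate, via chloroethynyl ether 13 (not isolated), via lithium acetylide 14 (not isolated)
Conditions: n-BuLi (2.2 equiv), THF, −78 °C; then MeOH, −78 °C; cold work-up, used at once
Reagents that add atoms: none
Why: Dehydrochlorination to the chloroalkyne and lithium–chlorine exchange (the dichlorovinyl ether route to ynol ethers) are fast at −78 °C, where the benzoate flanked by two ortho substituents should resist addition.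

Step 8
Reactants: 16 hexanal; 17 2,3-dibromopropene
Product: 18 2-bromonon-1-en-4-ol (racemic)
Conditions: In powder, THF/H2O (1:1), rt
Reagents that add atoms: none
Why: Barbier allylation, in which indium should insert only into the allylic C–Br bond and leave the vinylic bromide in place; the carbinol centre is racemic and is removed in step 9.

Step 9
Reactants: 18 2-bromonon-1-en-4-ol
Product: 19 2-bromonon-1-en-4-one
Conditions: Dess–Martin periodinane, NaHCO3, CH2Cl2, 0 °C → rt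
Reagents that add atoms: none
Why: Dess–Martin oxidation under buffered neutral conditions should keep the β,γ double bond from moving into conjugation.

Step 10
Reactants: 19 2-bromonon-1-en-4-one
Product: 20 2-(2-bromoprop-2-en-1-yl)-2-pentyl-1,3-dioxolane
Conditions: Me3SiOCH2CH2OSiMe3, Me3SiOTf (cat.), CH2Cl2, −78 °C; pyridine quench
Reagents that add atoms: 1,2-bis(trimethylsilyloxy)ethane, C[Si](C)(C)OCCO[Si](C)(C)C
Why: Noyori ketalisation is the standard way to protect a β,γ-unsaturated ketone without double-bond migration.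

Step 11
Reactants: 20 2-(2-bromoprop-2-en-1-yl)-2-pentyl-1,3-dioxolane; 21 3-[(tert-butyldimethylsilyl)oxy]propanal
Product: 23 1-[(tert-butyldimethylsilyl)oxy]-4-methylidene-5-(2-pentyl-1,3-dioxolan-2-yl)pentan-3-ol (racemic), via alkenyllithium 22 (not isolated)
Conditions: t-BuLi (2.1 equiv), Et2O, −78 °C; then 21, −78 °C; aq. NH4Cl
Reagents that add atoms: none
Why: Bromine–lithium exchange on the 2-bromoalkene and 1,2-addition of the alkenyllithium to the aldehyde; the carbinol centre is racemic and is oxidised away in step 12.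

Step 12
Reactants: 23 1-[(tert-butyldimethylsilyl)oxy]-4-methylidene-5-(2-pentyl-1,3-dioxolan-2-yl)pentan-3-ol
Product: 24 1-[(tert-butyldimethylsilyl)oxy]-4-methylidene-5-(2-pentyl-1,3-dioxolan-2-yl)pentan-3-one
Conditions: Dess–Martin periodinane, NaHCO3, CH2Cl2, 0 °C
Reagents that add atoms: none
Why: Dess–Martin oxidation of the allylic alcohol should give the α-methylene ketone without acid or base that could eliminate the β-silyloxy group.

Step 13
Reactants: 24 1-[(tert-butyldimethylsilyl)oxy]-4-methylidene-5-(2-pentyl-1,3-dioxolan-2-yl)pentan-3-one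
Product: 27 1-[(tert-butyldimethylsilyl)oxy]-2-diazo-4-methylidene-5-(2-pentyl-1,3-dioxolan-2-yl)pentan-3-one, via lithium enolate 25 (not isolated), via trifluoroacetyl diketone 26 (not isolated)
Conditions: LiN(SiMe3)2, THF, −78 °C; CF3CO2CH2CF3, −78 °C; aq. NH4Cl, crude 26 taken on at once; then MsN3, Et3N, H2O (1 equiv), MeCN, rt
Reagents that add atoms: methanesulfonyl azide, CS(=O)(=O)N=[N+]=[N-] (the two diazo nitrogens); 2,2,2-trifluoroethyl trifluoroacetate, O=C(OCC(F)(F)F)C(F)(F)F (trifluoroacetyl group of 26 only)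
Why: Detrifluoroacetylative diazo transfer (Danheiser's variant of the Regitz reaction), in which kinetic deprotonation is possible only at the saturated α'-methylene, trifluoroacetylation activates that carbon and the sulfonyl azide delivers N2 with loss of the trifluoroacetyl group.

Step 14
Reactants: 27 1-[(tert-butyldimethylsilyl)oxy]-2-diazo-4-methylidene-5-(2-pentyl-1,3-dioxolan-2-yl)pentan-3-one; 15 benzyl 4,6-bis(benzyloxy)-3-(ethynyloxy)-2-[(2-pentyl-1,3-dioxolan-2-yl)methyl]benzoate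
Product: 32 benzyl 4,6-bis(benzyloxy)-3-{2-[(tert-butyldimethylsilyloxy)methyl]-5-hydroxy-3-[(2-pentyl-1,3-dioxolan-2-yl)methyl]phenoxy}-2-[(2-pentyl-1,3-dioxolan-2-yl)methyl]benzoate, via vinylketene 28 (not isolated), via vinylcyclobutenone 29 (not isolated), via dienylketene 30 (not isolated), via cyclohexadienone 31 (not isolated)
Conditions: hν (300 nm, Pyrex), degassed ClCH2CH2Cl, rt; then 80 °C
Reagents that add atoms: none
Why: Photolysis expels N2 and the alkenyl group migrates (Wolff rearrangement) to vinylketene 28, whose ketene C=C adds the ynol ether in a [2+2] cycloaddition to 4-vinylcyclobutenone 29; four-electron electrocyclic opening to dienylketene 30, six-electron electrocyclic closure to dienone 31 and enolisation then give the phenol. The closest known reaction is the Danheiser benzannulation of α-diazo enones with alkoxy- and siloxyalkynes, run here with an aryloxyalkyne. Ring B closes by the 6π electrocyclisation that forms C5–C6, after the cycloaddition has made C6–C7 and C8–C8a. No stereocentre results, since the quaternary carbon of 29 is racemic and becomes aromatic. The step needs regioselective cycloaddition: the ether oxygen makes the unsubstituted alkyne carbon the nucleophile, so it should bond to the ketene carbonyl carbon and place the aryloxy group meta to the new hydroxyl and next to the silyloxymethyl carbon. It also needs Wolff migration to beat a 1,2-hydrogen shift, which direct, unsensitised, metal-free irradiation favours, and opening of 29 is reversible at 80 °C so material should funnel through the isomer of 30 that can cyclise.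

Step 15
Reactants: 32 benzyl 4,6-bis(benzyloxy)-3-{2-[(tert-butyldimethylsilyloxy)methyl]-5-hydroxy-3-[(2-pentyl-1,3-dioxolan-2-yl)methyl]phenoxy}-2-[(2-pentyl-1,3-dioxolan-2-yl)methyl]benzoate
Product: 33 benzyl 4,6-bis(benzyloxy)-3-{2-[(tert-butyldimethylsilyloxy)methyl]-5-methoxy-3-[(2-pentyl-1,3-dioxolan-2-yl)methyl]phenoxy}-2-[(2-pentyl-1,3-dioxolan-2-yl)methyl]benzoate
Conditions: MeI, K2CO3, acetone, 50 °C
Reagents that add atoms: iodomethane, CI
Why: Williamson methylation of the only free, unhindered phenol sets the C6 methoxy group.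

Step 16
Reactants: 33 benzyl 4,6-bis(benzyloxy)-3-{2-[(tert-butyldimethylsilyloxy)methyl]-5-methoxy-3-[(2-pentyl-1,3-dioxolan-2-yl)methyl]phenoxy}-2-[(2-pentyl-1,3-dioxolan-2-yl)methyl]benzoate
Product: 34 benzyl 4,6-bis(benzyloxy)-3-{2-(hydroxymethyl)-5-methoxy-3-[(2-pentyl-1,3-dioxolan-2-yl)methyl]phenoxy}-2-[(2-pentyl-1,3-dioxolan-2-yl)methyl]benzoate
Conditions: Bu4NF, THF, 0 °C → rt
Reagents that add atoms: none
Why: Fluoride-mediated desilylation frees the benzylic alcohol and leaves ketals, benzyl ethers and the hindered ester alone.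

Step 17
Reactants: 34 benzyl 4,6-bis(benzyloxy)-3-{2-(hydroxymethyl)-5-methoxy-3-[(2-pentyl-1,3-dioxolan-2-yl)methyl]phenoxy}-2-[(2-pentyl-1,3-dioxolan-2-yl)methyl]benzoate
Product: 35 benzyl 4,6-bis(benzyloxy)-3-{2-formyl-5-methoxy-3-[(2-pentyl-1,3-dioxolan-2-yl)methyl]phenoxy}-2-[(2-pentyl-1,3-dioxolan-2-yl)methyl]benzoate
Conditions: Dess–Martin periodinane, NaHCO3, CH2Cl2, rt
Reagents that add atoms: none
Why: Dess–Martin oxidation copes with the doubly ortho-substituted benzylic alcohol, and the still-ketalised side chain cannot undergo aldol closure onto the new aldehyde.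

Step 18
Reactants: 35 benzyl 4,6-bis(benzyloxy)-3-{2-formyl-5-methoxy-3-[(2-pentyl-1,3-dioxolan-2-yl)methyl]phenoxy}-2-[(2-pentyl-1,3-dioxolan-2-yl)methyl]benzoate
Product: 36 benzyl 4,6-bis(benzyloxy)-3-{2-carboxy-5-methoxy-3-[(2-pentyl-1,3-dioxolan-2-yl)methyl]phenoxy}-2-[(2-pentyl-1,3-dioxolan-2-yl)methyl]benzoate
Conditions: NaClO2, NaH2PO4, 2-methyl-2-butene, t-BuOH/H2O, rt
Reagents that add atoms: sodium chlorite, [Na+].[O-]Cl=O
Why: Pinnick oxidation takes the aldehyde to the C1 carboxylic acid at mild pH, with the alkene scavenger shielding the electron-rich rings from hypochlorous acid.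

Step 19
Reactants: 36 benzyl 4,6-bis(benzyloxy)-3-{2-carboxy-5-methoxy-3-[(2-pentyl-1,3-dioxolan-2-yl)methyl]phenoxy}-2-[(2-pentyl-1,3-dioxolan-2-yl)methyl]benzoate
Product: 37 benzyl 4,6-bis(benzyloxy)-3-[2-carboxy-5-methoxy-3-(2-oxoheptyl)phenoxy]-2-(2-oxoheptyl)benzoate
Conditions: 2 M aq. HCl, THF, rt → 40 °C; crude taken on
Reagents that add atoms: water, O
Why: Acid-catalysed ketal hydrolysis frees both ketones under aqueous, non-dehydrating conditions in which the ring A keto ester should stay open (the ring B keto acid may sit partly as its lactol).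

Step 20
Reactants: 37 benzyl 4,6-bis(benzyloxy)-3-[2-carboxy-5-methoxy-3-(2-oxoheptyl)phenoxy]-2-(2-oxoheptyl)benzoate
Product: 38 benzyl 4,6-bis(benzyloxy)-3-[(6-methoxy-1-oxo-3-pentyl-1H-isochromen-8-yl)oxy]-2-(2-oxoheptyl)benzoate
Conditions: Ac2O, pyridine, 60 °C
Reagents that add atoms: none
Why: Enol lactonisation through the mixed anhydride activates only the free ring B carboxyl, whose neighbouring ketone closes the six-membered pyranone, while the benzyl ester of ring A cannot be activated.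

Step 21
Reactants: 38 benzyl 4,6-bis(benzyloxy)-3-[(6-methoxy-1-oxo-3-pentyl-1H-isochromen-8-yl)oxy]-2-(2-oxoheptyl)benzoate
Product: 39 beta-collatolic acid (4,6-dihydroxy-3-[(6-methoxy-1-oxo-3-pentyl-1H-isochromen-8-yl)oxy]-2-(2-oxoheptyl)benzoic acid)
Conditions: H2 (1 atm), Pd/C, EtOAc, rt; stopped when the benzyl groups are gone
Reagents that add atoms: none
Why: Hydrogenolysis cleaves the two benzyl ethers and the benzyl ester under neutral conditions, faster than the trisubstituted enol-lactone double bond should be reduced and without acid that could lactonise ring A.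

**Compound list**

1 | orsellinic acid | Cc1cc(O)cc(O)c1C(=O)O | starting material
2 | benzyl 2,4-bis(benzyloxy)-6-methylbenzoate | Cc1cc(OCc2ccccc2)cc(OCc2ccccc2)c1C(=O)OCc1ccccc1 | intermediate
3 | benzyl 4,6-bis(benzyloxy)-3-bromo-2-methylbenzoate | Cc1c(Br)c(OCc2ccccc2)cc(OCc2ccccc2)c1C(=O)OCc1ccccc1 | intermediate
4 | N-methoxy-N-methylhexanamide | CCCCCC(=O)N(C)OC | starting material
5 | lithiated toluate (benzylic lithium derivative of 3) | [Li]Cc1c(Br)c(OCc2ccccc2)cc(OCc2ccccc2)c1C(=O)OCc1ccccc1 | intermediate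
6 | benzyl 4,6-bis(benzyloxy)-3-bromo-2-(2-oxoheptyl)benzoate | CCCCCC(=O)Cc1c(Br)c(OCc2ccccc2)cc(OCc2ccccc2)c1C(=O)OCc1ccccc1 | intermediate
7 | benzyl 4,6-bis(benzyloxy)-3-bromo-2-[(2-pentyl-1,3-dioxolan-2-yl)methyl]benzoate | CCCCCC1(Cc2c(Br)c(OCc3ccccc3)cc(OCc3ccccc3)c2C(=O)OCc2ccccc2)OCCO1 | intermediate
8 | benzyl 4,6-bis(benzyloxy)-2-[(2-pentyl-1,3-dioxolan-2-yl)methyl]-3-(4,4,5,5-tetramethyl-1,3,2-dioxaborolan-2-yl)benzoate | CCCCCC1(Cc2c(B3OC(C)(C)C(C)(C)O3)c(OCc3ccccc3)cc(OCc3ccccc3)c2C(=O)OCc2ccccc2)OCCO1 | intermediate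
9 | benzyl 4,6-bis(benzyloxy)-3-hydroxy-2-[(2-pentyl-1,3-dioxolan-2-yl)methyl]benzoate | CCCCCC1(Cc2c(O)c(OCc3ccccc3)cc(OCc3ccccc3)c2C(=O)OCc2ccccc2)OCCO1 | intermediate
10 | trichloroethylene | ClC=C(Cl)Cl | starting material
11 | dichloroacetylene | ClC#CCl | intermediate
12 | benzyl 4,6-bis(benzyloxy)-3-{[(E)-1,2-dichloroethenyl]oxy}-2-[(2-pentyl-1,3-dioxolan-2-yl)methyl]benzoate | Cl/C=C(/Cl)Oc1c(OCc2ccccc2)cc(OCc2ccccc2)c(C(=O)OCc2ccccc2)c1CC1(CCCCC)OCCO1 | intermediate
13 | benzyl 4,6-bis(benzyloxy)-3-[(chloroethynyl)oxy]-2-[(2-pentyl-1,3-dioxolan-2-yl)methyl]benzoate | ClC#COc1c(OCc2ccccc2)cc(OCc2ccccc2)c(C(=O)OCc2ccccc2)c1CC1(CCCCC)OCCO1 | intermediate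
14 | lithium acetylide of 15 | [Li]C#COc1c(OCc2ccccc2)cc(OCc2ccccc2)c(C(=O)OCc2ccccc2)c1CC1(CCCCC)OCCO1 | intermediate
15 | benzyl 4,6-bis(benzyloxy)-3-(ethynyloxy)-2-[(2-pentyl-1,3-dioxolan-2-yl)methyl]benzoate | C#COc1c(OCc2ccccc2)cc(OCc2ccccc2)c(C(=O)OCc2ccccc2)c1CC1(CCCCC)OCCO1 | intermediate
16 | hexanal | CCCCCC=O | starting material
17 | 2,3-dibromopropene | C=C(Br)CBr | starting material
18 | 2-bromonon-1-en-4-ol (racemic) | C=C(Br)CC(O)CCCCC | intermediate
19 | 2-bromonon-1-en-4-one | C=C(Br)CC(=O)CCCCC | intermediate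
20 | 2-(2-bromoprop-2-en-1-yl)-2-pentyl-1,3-dioxolane | C=C(Br)CC1(CCCCC)OCCO1 | intermediate
21 | 3-[(tert-butyldimethylsilyl)oxy]propanal | O=CCCO[Si](C)(C)C(C)(C)C | starting material
22 | 2-lithio alkene from 20 | [Li]C(=C)CC1(CCCCC)OCCO1 | intermediate
23 | 1-[(tert-butyldimethylsilyl)oxy]-4-methylidene-5-(2-pentyl-1,3-dioxolan-2-yl)pentan-3-ol (racemic) | C=C(CC1(CCCCC)OCCO1)C(O)CCO[Si](C)(C)C(C)(C)C | intermediate
24 | 1-[(tert-butyldimethylsilyl)oxy]-4-methylidene-5-(2-pentyl-1,3-dioxolan-2-yl)pentan-3-one | C=C(CC1(CCCCC)OCCO1)C(=O)CCO[Si](C)(C)C(C)(C)C | intermediate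
25 | lithium enolate of 24 | [Li]OC(=CCO[Si](C)(C)C(C)(C)C)C(=C)CC1(CCCCC)OCCO1 | intermediate
26 | 3-{[(tert-butyldimethylsilyl)oxy]methyl}-1,1,1-trifluoro-5-methylidene-6-(2-pentyl-1,3-dioxolan-2-yl)hexane-2,4-dione (racemic) | C=C(CC1(CCCCC)OCCO1)C(=O)C(CO[Si](C)(C)C(C)(C)C)C(=O)C(F)(F)F | intermediate
27 | 1-[(tert-butyldimethylsilyl)oxy]-2-diazo-4-methylidene-5-(2-pentyl-1,3-dioxolan-2-yl)pentan-3-one | [N-]=[N+]=C(CO[Si](C)(C)C(C)(C)C)C(=O)C(=C)CC1(CCCCC)OCCO1 | intermediate
28 | vinylketene: 2-{[(tert-butyldimethylsilyl)oxy]methyl}-3-[(2-pentyl-1,3-dioxolan-2-yl)methyl]buta-1,3-dien-1-one | O=C=C(CO[Si](C)(C)C(C)(C)C)C(=C)CC1(CCCCC)OCCO1 | intermediate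
29 | vinylcyclobutenone: 3-aryloxy-4-(silyloxymethyl)-4-alkenylcyclobut-2-en-1-one (racemic; aryl = ring A of 15) | O=C1C=C(Oc2c(OCc3ccccc3)cc(OCc3ccccc3)c(C(=O)OCc3ccccc3)c2CC2(CCCCC)OCCO2)C1(CO[Si](C)(C)C(C)(C)C)C(=C)CC1(CCCCC)OCCO1 | intermediate
30 | dienylketene: 3-aryloxy-4-(silyloxymethyl)-5-substituted hexa-1,3,5-trien-1-one (ketenyl and alkenyl groups cis) | O=C=C/C(Oc1c(OCc2ccccc2)cc(OCc2ccccc2)c(C(=O)OCc2ccccc2)c1CC1(CCCCC)OCCO1)=C(\C(=C)CC1(CCCCC)OCCO1)CO[Si](C)(C)C(C)(C)C | intermediate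
31 | cyclohexadienone: 3-aryloxy-4-(silyloxymethyl)-5-[(2-pentyl-1,3-dioxolan-2-yl)methyl]cyclohexa-2,4-dien-1-one | O=C1C=C(Oc2c(OCc3ccccc3)cc(OCc3ccccc3)c(C(=O)OCc3ccccc3)c2CC2(CCCCC)OCCO2)C(CO[Si](C)(C)C(C)(C)C)=C(CC2(CCCCC)OCCO2)C1 | intermediate
32 | benzyl 4,6-bis(benzyloxy)-3-{2-[(tert-butyldimethylsilyloxy)methyl]-5-hydroxy-3-[(2-pentyl-1,3-dioxolan-2-yl)methyl]phenoxy}-2-[(2-pentyl-1,3-dioxolan-2-yl)methyl]benzoate | Oc1cc(Oc2c(OCc3ccccc3)cc(OCc3ccccc3)c(C(=O)OCc3ccccc3)c2CC2(CCCCC)OCCO2)c(CO[Si](C)(C)C(C)(C)C)c(CC2(CCCCC)OCCO2)c1 | intermediate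
33 | benzyl 4,6-bis(benzyloxy)-3-{2-[(tert-butyldimethylsilyloxy)methyl]-5-methoxy-3-[(2-pentyl-1,3-dioxolan-2-yl)methyl]phenoxy}-2-[(2-pentyl-1,3-dioxolan-2-yl)methyl]benzoate | COc1cc(Oc2c(OCc3ccccc3)cc(OCc3ccccc3)c(C(=O)OCc3ccccc3)c2CC2(CCCCC)OCCO2)c(CO[Si](C)(C)C(C)(C)C)c(CC2(CCCCC)OCCO2)c1 | intermediate
34 | benzyl 4,6-bis(benzyloxy)-3-{2-(hydroxymethyl)-5-methoxy-3-[(2-pentyl-1,3-dioxolan-2-yl)methyl]phenoxy}-2-[(2-pentyl-1,3-dioxolan-2-yl)methyl]benzoate | COc1cc(Oc2c(OCc3ccccc3)cc(OCc3ccccc3)c(C(=O)OCc3ccccc3)c2CC2(CCCCC)OCCO2)c(CO)c(CC2(CCCCC)OCCO2)c1 | intermediate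
35 | benzyl 4,6-bis(benzyloxy)-3-{2-formyl-5-methoxy-3-[(2-pentyl-1,3-dioxolan-2-yl)methyl]phenoxy}-2-[(2-pentyl-1,3-dioxolan-2-yl)methyl]benzoate | COc1cc(Oc2c(OCc3ccccc3)cc(OCc3ccccc3)c(C(=O)OCc3ccccc3)c2CC2(CCCCC)OCCO2)c(C=O)c(CC2(CCCCC)OCCO2)c1 | intermediate
36 | benzyl 4,6-bis(benzyloxy)-3-{2-carboxy-5-methoxy-3-[(2-pentyl-1,3-dioxolan-2-yl)methyl]phenoxy}-2-[(2-pentyl-1,3-dioxolan-2-yl)methyl]benzoate | COc1cc(Oc2c(OCc3ccccc3)cc(OCc3ccccc3)c(C(=O)OCc3ccccc3)c2CC2(CCCCC)OCCO2)c(C(=O)O)c(CC2(CCCCC)OCCO2)c1 | intermediate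
37 | benzyl 4,6-bis(benzyloxy)-3-[2-carboxy-5-methoxy-3-(2-oxoheptyl)phenoxy]-2-(2-oxoheptyl)benzoate | COc1cc(Oc2c(OCc3ccccc3)cc(OCc3ccccc3)c(C(=O)OCc3ccccc3)c2CC(=O)CCCCC)c(C(=O)O)c(CC(=O)CCCCC)c1 | intermediate
38 | benzyl 4,6-bis(benzyloxy)-3-[(6-methoxy-1-oxo-3-pentyl-1H-isochromen-8-yl)oxy]-2-(2-oxoheptyl)benzoate | CCCCCC(=O)Cc1c(Oc2cc(OC)cc3cc(CCCCC)oc(=O)c23)c(OCc2ccccc2)cc(OCc2ccccc2)c1C(=O)OCc1ccccc1 | intermediate
39 | beta-collatolic acid | CCCCCC(=O)Cc1c(Oc2cc(OC)cc3cc(CCCCC)oc(=O)c23)c(O)cc(O)c1C(=O)O | target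

**Count and risks**

Total steps: 21. Longest linear sequence: 15 steps (steps 1–7, then 14–21); the diazo enone branch (steps 8–13) has 6 steps.

Steps most likely to fail:

Step 14. The keto carbene may undergo a 1,2-hydrogen shift from the silyloxymethyl group faster than the alkenyl group migrates, and capture of the ketene by the crowded, less electron-rich aryloxyalkyne may lose out to ketene dimerisation. The fallback makes the diaryl ether by cross-coupling; it sets out from phenol 9 and amide 4 and returns at 38. Commercial methyl orsellinate would be methylated at the non-chelated hydroxyl (MeI 1 equiv, K2CO3, acetone) to methyl 2-hydroxy-4-methoxy-6-methylbenzoate F1. Its dianion (LiN(i-Pr)2, 2.5 equiv, THF, −78 °C) would be acylated with 4 to methyl 2-hydroxy-4-methoxy-6-(2-oxoheptyl)benzoate F2. TsOH in warm toluene would close F2 to 8-hydroxy-6-methoxy-3-pentyl-1H-isochromen-1-one F3, and Tf2O with pyridine would give 6-methoxy-1-oxo-3-pentyl-1H-isochromen-8-yl trifluoromethanesulfonate F4. Palladium-catalysed C–O coupling (Pd(OAc)2, t-BuXPhos, K3PO4, toluene, 100 °C) of F4 with 9 would give benzyl 4,6-bis(benzyloxy)-3-[(6-methoxy-1-oxo-3-pentyl-1H-isochromen-8-yl)oxy]-2-[(2-pentyl-1,3-dioxolan-2-yl)methyl]benzoate F5. 2 M HCl in THF would then free the ring A ketone and deliver 38, ready for step 21.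

Step 13. β-Elimination of silanolate from the enolate or from the trifluoroacetyl diketone, or conjugate addition of the amide base to the α-methylene ketone, may pre-empt acylation and diazo transfer at the branched carbon. The fallback builds the substituted diazo carbon by C–C bond formation on a terminal diazo ketone; it sets out from bromide 20 and returns at 27. Alkenyllithium 22 would be acylated with N-methoxy-N-methylacetamide to 3-methylidene-4-(2-pentyl-1,3-dioxolan-2-yl)butan-2-one F6. The same detrifluoroacetylative diazo transfer, now at a methyl group, would give 1-diazo-3-methylidene-4-(2-pentyl-1,3-dioxolan-2-yl)butan-2-one F7. DBU-catalysed aldol addition of the diazo carbon to formaldehyde (paraformaldehyde, MeCN) would give 2-diazo-1-hydroxy-4-methylidene-5-(2-pentyl-1,3-dioxolan-2-yl)pentan-3-one F8, and TBSCl with imidazole would silylate it to 27.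

Step 7. Addition of butyllithium to the benzyl ester or metalation next to a benzyl ether oxygen may compete with the elimination–exchange sequence, and the terminal aryloxyalkyne may polymerise on work-up. The fallback reaches the alkyne by dehydrobromination with an amide base, the reagent class step 3 already relies on beside this ester; it sets out from phenol 9 and returns at acetylide 14, hence 15. Transfer vinylation ([Ir(cod)Cl]2, Na2CO3, vinyl acetate, toluene, 100 °C) would give benzyl 4,6-bis(benzyloxy)-3-(ethenyloxy)-2-[(2-pentyl-1,3-dioxolan-2-yl)methyl]benzoate F9. Br2 in CH2Cl2 at −78 °C would add to the enol ether to give benzyl 4,6-bis(benzyloxy)-3-(1,2-dibromoethoxy)-2-[(2-pentyl-1,3-dioxolan-2-yl)methyl]benzoate F10. Et3N would eliminate HBr to benzyl 4,6-bis(benzyloxy)-3-{[(Z)-2-bromoethenyl]oxy}-2-[(2-pentyl-1,3-dioxolan-2-yl)methyl]benzoate F11. LiN(i-Pr)2 (2.2 equiv, THF, −78 °C) would then eliminate again and deprotonate to 14, quenched with MeOH to 15.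

**Further compounds**

F1 | step 14 | methyl 2-hydroxy-4-methoxy-6-methylbenzoate | COC(=O)c1c(C)cc(OC)cc1O
F2 | step 14 | methyl 2-hydroxy-4-methoxy-6-(2-oxoheptyl)benzoate | CCCCCC(=O)Cc1cc(OC)cc(O)c1C(=O)OC
F3 | step 14 | 8-hydroxy-6-methoxy-3-pentyl-1H-isochromen-1-one | CCCCCc1cc2cc(OC)cc(O)c2c(=O)o1
F4 | step 14 | 6-methoxy-1-oxo-3-pentyl-1H-isochromen-8-yl trifluoromethanesulfonate | CCCCCc1cc2cc(OC)cc(OS(=O)(=O)C(F)(F)F)c2c(=O)o1
F5 | step 14 | benzyl 4,6-bis(benzyloxy)-3-[(6-methoxy-1-oxo-3-pentyl-1H-isochromen-8-yl)oxy]-2-[(2-pentyl-1,3-dioxolan-2-yl)methyl]benzoate | CCCCCc1cc2cc(OC)cc(Oc3c(OCc4ccccc4)cc(OCc4ccccc4)c(C(=O)OCc4ccccc4)c3CC3(CCCCC)OCCO3)c2c(=O)o1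
F6 | step 13 | 3-methylidene-4-(2-pentyl-1,3-dioxolan-2-yl)butan-2-one | CC(=O)C(=C)CC1(CCCCC)OCCO1
F7 | step 13 | 1-diazo-3-methylidene-4-(2-pentyl-1,3-dioxolan-2-yl)butan-2-one | [N-]=[N+]=CC(=O)C(=C)CC1(CCCCC)OCCO1
F8 | step 13 | 2-diazo-1-hydroxy-4-methylidene-5-(2-pentyl-1,3-dioxolan-2-yl)pentan-3-one | [N-]=[N+]=C(CO)C(=O)C(=C)CC1(CCCCC)OCCO1
F9 | step 7 | benzyl 4,6-bis(benzyloxy)-3-(ethenyloxy)-2-[(2-pentyl-1,3-dioxolan-2-yl)methyl]benzoate | C=COc1c(OCc2ccccc2)cc(OCc2ccccc2)c(C(=O)OCc2ccccc2)c1CC1(CCCCC)OCCO1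
F10 | step 7 | benzyl 4,6-bis(benzyloxy)-3-(1,2-dibromoethoxy)-2-[(2-pentyl-1,3-dioxolan-2-yl)methyl]benzoate (racemic) | BrCC(Br)Oc1c(OCc2ccccc2)cc(OCc2ccccc2)c(C(=O)OCc2ccccc2)c1CC1(CCCCC)OCCO1
F11 | step 7 | benzyl 4,6-bis(benzyloxy)-3-{[(Z)-2-bromoethenyl]oxy}-2-[(2-pentyl-1,3-dioxolan-2-yl)methyl]benzoate | Br/C=C\Oc1c(OCc2ccccc2)cc(OCc2ccccc2)c(C(=O)OCc2ccccc2)c1CC1(CCCCC)OCCO1
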